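**Plan**

1. Numbering: C1 is the benzylic CH2, C2 the acetoxy carbon (R), C3–C7 the five methylenes, C8 the ketone carbon, C9–C13 the pentyl group.
2. Feature used: C2 (O–CH) and C8 (C=O) are linked by exactly five CH2 groups, so they are ring atoms 8 and 2 of an oxocan-2-one; removing the ring oxygen leaves a cycloheptanone with C8 as carbonyl and C2 as its substituted α-carbon.
3. Cuts, in retrosynthetic order: the aryl O–benzyl and acetyl C–O bonds; C8–C9 (pentyl Grignard on a Weinreb amide); the acyl C8–O bond of the lactone; the C2–O bond (oxygen inserted into C2–C8); the C1=C2 double bond (hydrogenation after aldol condensation).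
4. Forward: cycloheptanone and 3,5-bis(benzyloxy)benzaldehyde are condensed, the exocyclic alkene is hydrogenated, and the seven-membered ring is expanded to the eight-membered lactone (the only ring-forming event). The lactone is then opened, extended by pentyl, acetylated and debenzylated.
5. Stereochemistry: C2 is set as a C–H centre by iridium-catalysed asymmetric hydrogenation and becomes the C–O centre with retention during the oxygen insertion; no later step breaks a bond at C2.

Key step: step 3

The tBu-PHOX ligand is used as the enantiomer that delivers hydrogen to the alkene face giving (R)-5 (BArF = tetrakis[3,5-bis(trifluoromethyl)phenyl]borate).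

**Route**

Step 1
Reactants: 1 cycloheptanone; 2 3,5-bis(benzyloxy)benzaldehyde
Product: 4 (E)-2-[3,5-bis(benzyloxy)benzylidene]cycloheptan-1-one, via aldol adduct 3 (not isolated)
Conditions: 1 (4 equiv), NaOH (cat., aq), EtOH/THF, 50 °C
Reagents that add atoms: none
Why: Claisen–Schmidt (crossed aldol) condensation: only 1 can enolise and only 2 is a reactive electrophile, the excess of 1 holds back a second condensation at C7, and base-mediated E1cB loss of water from aldol 3 gives the conjugated alkene with the aryl group anti to the carbonyl (E).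

Step 2
Reactants: 4 (E)-2-[3,5-bis(benzyloxy)benzylidene]cycloheptan-1-one
Product: 5 (R)-2-[3,5-bis(benzyloxy)benzyl]cycloheptan-1-one
Conditions: H2 (20 bar), [Ir(cod)(tBu-PHOX)]BArF (2 mol %) of the enantiomeric series that gives the R ketone, CH2Cl2, rt
Reagents that add atoms: none
Why: Iridium-catalysed asymmetric hydrogenation of an α-arylidene cycloalkanone with a cationic phosphinooxazoline complex, a catalyst class established for exocyclic trisubstituted enones of ring sizes five to seven: the chiral N,P ligand decides which face of the s-cis-locked alkene receives hydrogen and thereby sets C2 as R, while the base-free medium leaves the new enolisable centre and the benzyl ethers alone.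

Step 3
Reactants: 5 (R)-2-[3,5-bis(benzyloxy)benzyl]cycloheptan-1-one
Product: 7 (R)-8-[3,5-bis(benzyloxy)benzyl]oxocan-2-one, via Criegee adduct 6 (not isolated)
Conditions: mCPBA (2 equiv), NaHCO3, CH2Cl2, 0 °C to rt, dark
Reagents that add atoms: mCPBA (3-chloroperoxybenzoic acid), OOC(=O)c1cccc(Cl)c1
Why: Baeyer–Villiger oxidation: the peracid adds to the carbonyl of 5 to give Criegee adduct 6, in which the ring bond C8–C2 lying antiperiplanar to the O–O bond shifts to oxygen as 3-chlorobenzoate departs. The closest known reaction type is the peracid oxidation of 2-alkylcycloalkanones to ω-alkyl lactones. The oxocan-2-one ring is formed by one-atom ring expansion of the seven-membered carbocycle (oxygen inserted between C8 and C2), not by end-to-end lactonisation, so no medium-ring cyclisation has to be achieved. The C2–O stereocentre is under substrate control: the 1,2-shift is concerted and suprafacial, the migrating carbon keeps its configuration, and R in 5 becomes R in 7. The step needs regioselectivity for C2 over the C7 methylene, which the higher migratory aptitude of the secondary carbon should provide, and chemoselectivity for the ketone over the electron-rich aryl ring, which the cold, buffered, stoichiometric peracid should provide. The bicarbonate also keeps the medium free of acid that could enolise C2 of 5 before the shift.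

Step 4
Reactants: 7 (R)-8-[3,5-bis(benzyloxy)benzyl]oxocan-2-one
Product: 8 (R)-8-[3,5-bis(benzyloxy)phenyl]-7-hydroxy-N-methoxy-N-methyloctanamide
Conditions: MeNH(OMe)·HCl (3 equiv), AlMe3 (3 equiv), CH2Cl2, 0 °C to rt; then 1 M HCl, 0 °C
Reagents that add atoms: N,O-dimethylhydroxylamine hydrochloride, CNOC.Cl
Why: Weinreb aminolysis of a lactone by the chloro(methyl)aluminium amide formed in the flask: the amide nitrogen attacks the acyl carbon C8 and the ring opens by acyl–oxygen cleavage, so the C2–O bond and its R configuration are untouched and the strained eight-membered ring has no tendency to re-close.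

Step 5
Reactants: 8 (R)-8-[3,5-bis(benzyloxy)phenyl]-7-hydroxy-N-methoxy-N-methyloctanamide; 9 pentylmagnesium bromide
Product: 11 (R)-1-[3,5-bis(benzyloxy)phenyl]-2-hydroxytridecan-8-one, via magnesium hemiaminal chelate 10 (not isolated)
Conditions: 9 (3 equiv), THF, −20 °C to 0 °C; then 1 M HCl, 0 °C
Reagents that add atoms: pentylmagnesium bromide (compound 9), CCCCC[Mg]Br
Why: Weinreb ketone synthesis: the first equivalent of 9 deprotonates the hydroxyl, the second adds to the amide to give the five-membered magnesium chelate 10, which survives until the acidic quench and so cannot take up a further equivalent, giving the ketone without over-addition.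

Step 6
Reactants: 11 (R)-1-[3,5-bis(benzyloxy)phenyl]-2-hydroxytridecan-8-one
Product: 12 (R)-1-[3,5-bis(benzyloxy)phenyl]-8-oxotridecan-2-yl acetate
Conditions: Ac2O, pyridine, DMAP (cat.), CH2Cl2, 0 °C to rt
Reagents that add atoms: acetic anhydride, CC(=O)OC(C)=O
Why: DMAP-catalysed acylation of a secondary alcohol (Steglich-type acyl transfer) takes place at oxygen only, so C2 keeps its configuration, and the ketone and benzyl ethers are inert to acetic anhydride and pyridine at this temperature.

Step 7
Reactants: 12 (R)-1-[3,5-bis(benzyloxy)phenyl]-8-oxotridecan-2-yl acetate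
Product: 13 (R)-1-(3,5-dihydroxyphenyl)-8-oxotridecan-2-yl acetate
Conditions: H2 (1 atm), Pd/C (10 wt %), EtOAc, rt
Reagents that add atoms: none
Why: Heterogeneous palladium-catalysed hydrogenolysis cleaves only the two benzylic C–O bonds of the aryl benzyl ethers: the acetate sits on the homobenzylic carbon C2 and is not activated towards hydrogenolysis, and a dialkyl ketone is not reduced under one atmosphere of hydrogen in neutral ethyl acetate.

**Compound list**

1 | cycloheptanone | O=C1CCCCCC1 | starting material
2 | 3,5-bis(benzyloxy)benzaldehyde | O=Cc1cc(OCc2ccccc2)cc(OCc2ccccc2)c1 | starting material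
3 | 2-{[3,5-bis(benzyloxy)phenyl](hydroxy)methyl}cycloheptan-1-one (aldol adduct, diastereomer mixture, not isolated) | O=C1CCCCCC1C(O)c1cc(OCc2ccccc2)cc(OCc2ccccc2)c1 | intermediate
4 | (E)-2-[3,5-bis(benzyloxy)benzylidene]cycloheptan-1-one | O=C1CCCCC/C1=C\c1cc(OCc2ccccc2)cc(OCc2ccccc2)c1 | intermediate
5 | (R)-2-[3,5-bis(benzyloxy)benzyl]cycloheptan-1-one | O=C1CCCCC[C@@H]1Cc1cc(OCc2ccccc2)cc(OCc2ccccc2)c1 | intermediate
6 | (2R)-2-[3,5-bis(benzyloxy)benzyl]-1-hydroxycycloheptyl 3-chloroperoxybenzoate (Criegee adduct, not isolated) | OC1(OOC(=O)c2cccc(Cl)c2)CCCCC[C@@H]1Cc1cc(OCc2ccccc2)cc(OCc2ccccc2)c1 | intermediate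
7 | (R)-8-[3,5-bis(benzyloxy)benzyl]oxocan-2-one | O=C1CCCCC[C@H](Cc2cc(OCc3ccccc3)cc(OCc3ccccc3)c2)O1 | intermediate
8 | (R)-8-[3,5-bis(benzyloxy)phenyl]-7-hydroxy-N-methoxy-N-methyloctanamide | CON(C)C(=O)CCCCC[C@H](Cc1cc(OCc2ccccc2)cc(OCc2ccccc2)c1)O | intermediate
9 | pentylmagnesium bromide | CCCCC[Mg]Br | starting material
10 | bis(bromomagnesium) alkoxide of (2R)-1-[3,5-bis(benzyloxy)phenyl]-8-[methoxy(methyl)amino]tridecane-2,8-diol (magnesium hemiaminal chelate, not isolated) | CCCCCC(O[Mg]Br)(N(C)OC)CCCCC[C@H](Cc1cc(OCc2ccccc2)cc(OCc2ccccc2)c1)O[Mg]Br | intermediate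
11 | (R)-1-[3,5-bis(benzyloxy)phenyl]-2-hydroxytridecan-8-one | CCCCCC(=O)CCCCC[C@H](Cc1cc(OCc2ccccc2)cc(OCc2ccccc2)c1)O | intermediate
12 | (R)-1-[3,5-bis(benzyloxy)phenyl]-8-oxotridecan-2-yl acetate | CCCCCC(=O)CCCCC[C@H](Cc1cc(OCc2ccccc2)cc(OCc2ccccc2)c1)OC(C)=O | intermediate
13 | (R)-1-(3,5-dihydroxyphenyl)-8-oxotridecan-2-yl acetate | CCCCCC(=O)CCCCC[C@H](Cc1cc(O)cc(O)c1)OC(C)=O | target

**Step count**

Total steps: 7. Longest linear sequence: 7 steps (1 and 2 to 13).

**Steps most likely to fail**

Step 3 (oxygen insertion). The peracid may attack the electron-rich 3,5-dialkoxyaryl ring faster than it adds to the sluggish seven-membered ketone, and some migration of the C7 methylene may accompany the wanted shift. The fallback sets out from 5 and returns at 7; it lowers the electron density of the ring before the oxidation and keeps the same ring expansion. Hydrogenolysis of 5 (H2, Pd/C, EtOAc) should give (R)-2-(3,5-dihydroxybenzyl)cycloheptan-1-one F1. Acetylation (Ac2O, pyridine) should give (R)-2-(3,5-diacetoxybenzyl)cycloheptan-1-one F2, whose deactivated ring should tolerate excess mCPBA/NaHCO3 in CH2Cl2 at rt to 40 °C. The oxidation should then give (R)-8-(3,5-diacetoxybenzyl)oxocan-2-one F3. Pyrrolidine (CH2Cl2, 0 °C) should remove the two aryl acetates by aminolysis, which is much faster at aryl esters than at the lactone, to give (R)-8-(3,5-dihydroxybenzyl)oxocan-2-one F4. Benzyl bromide with K2CO3 in DMF at rt should then return 7.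

Step 2 (asymmetric hydrogenation). Facial discrimination at the exocyclic alkene may be insufficient, or the alkene may isomerise into the ring before reduction, both of which lower the enantiomeric purity of C2. The fallback sets out from 1 and returns at 5; it sets C2 by auxiliary-controlled alkylation instead of hydrogenation. Condensation of 1 with RAMP, (R)-1-amino-2-(methoxymethyl)pyrrolidine, should give cycloheptanone RAMP hydrazone F5. Deprotonation with LDA (THF, 0 °C) and alkylation at −78 °C with commercial 3,5-bis(benzyloxy)benzyl bromide, BrCc1cc(OCc2ccccc2)cc(OCc2ccccc2)c1, should give (R)-2-[3,5-bis(benzyloxy)benzyl]cycloheptanone RAMP hydrazone F6. The chelated lithium azaenolate exposes one face, and RAMP is the antipode that the established model predicts for the R ketone. Two-phase cleavage with saturated aqueous oxalic acid and Et2O, which does not epimerise the α-centre, should return 5 and the auxiliary.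

Step 1 (mono-condensation). A second condensation at C7 to the 2,7-bis(arylidene) ketone, self-condensation of cycloheptanone, or migration of the exocyclic alkene into the ring may erode the yield of 4. The fallback sets out from 1 and 2 and returns at 4; it is a directed aldol followed by separate elimination. The lithium enolate of 1 (LDA, THF, −78 °C) is treated with 2 and quenched cold to give aldol adduct 3, now isolated. MsCl and Et3N (CH2Cl2, 0 °C) should give 2-{[3,5-bis(benzyloxy)phenyl](methylsulfonyloxy)methyl}cycloheptan-1-one F7, and DBU (rt) should eliminate it to the (E)-enone 4.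

**Further compounds**

F1 | step 3 | (R)-2-(3,5-dihydroxybenzyl)cycloheptan-1-one | O=C1CCCCC[C@@H]1Cc1cc(O)cc(O)c1
F2 | step 3 | (R)-2-(3,5-diacetoxybenzyl)cycloheptan-1-one | O=C1CCCCC[C@@H]1Cc1cc(OC(C)=O)cc(OC(C)=O)c1
F3 | step 3 | (R)-8-(3,5-diacetoxybenzyl)oxocan-2-one | O=C1CCCCC[C@H](Cc2cc(OC(C)=O)cc(OC(C)=O)c2)O1
F4 | step 3 | (R)-8-(3,5-dihydroxybenzyl)oxocan-2-one | O=C1CCCCC[C@H](Cc2cc(O)cc(O)c2)O1
F5 | step 2 | cycloheptanone RAMP hydrazone, (R)-N-cycloheptylidene-2-(methoxymethyl)pyrrolidin-1-amine | COC[C@H]1CCCN1N=C1CCCCCC1
F6 | step 2 | (R)-2-[3,5-bis(benzyloxy)benzyl]cycloheptanone RAMP hydrazone | COC[C@H]1CCCN1N=C1CCCCC[C@@H]1Cc1cc(OCc2ccccc2)cc(OCc2ccccc2)c1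
F7 | step 1 | 2-{[3,5-bis(benzyloxy)phenyl](methylsulfonyloxy)methyl}cycloheptan-1-one | O=C1CCCCCC1C(OS(C)(=O)=O)c1cc(OCc2ccccc2)cc(OCc2ccccc2)c1
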